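Ring D, read back to the lactone oxidation level, is a trans-α,β-disubstituted γ-butyrolactone. The route rests on cutting two bonds at its adjacent carbons: the bond from the β-carbon to its methyl group, and the bond from the α-carbon (the future ring-fusion CH) to the benzylic CH2 of ring C. That leads to plain furan-2(5H)-one, MeMgBr and a benzylic bromide on the finished 12-membered macrolide, its phenol masked as a MOM ether. One flask, copper-catalysed enantioselective methyl addition followed by benzylation of the enolate, makes both bonds and both carbon stereocentres of ring D. Methyllithium and acid then convert the lactone into the cis-fused ketal that joins rings C and D.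

Key step: step 11

Assumption: the ferrocenyl diphosphine antipode named in step 11 is taken to deliver methyl so that the β-carbon becomes S; if a model run with benzyl bromide shows the opposite sense, the mirror-image ligand (also commercial) is used.

Step 1
Reactants: 1 3,5-dimethoxybenzyl bromide; 2 5-bromopent-1-ene
Product: 4 1-(hex-5-en-1-yl)-3,5-dimethoxybenzene, via pent-4-enylmagnesium bromide 3 (not isolated)
Conditions: 2, Mg, THF, rt; then 1, Li2CuCl4 (3 mol %), THF, −20 → 0 °C
Reagents that add atoms: none
Why: Copper-catalysed (Kochi-type) cross-coupling of a primary alkyl Grignard reagent with a benzylic bromide is a dependable sp3–sp3 bond formation, the pent-4-enyl Grignard reagent does not cyclise, and the product is symmetric, so the next substitution has only one productive regiochemistry.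

Step 2
Reactants: 4 1-(hex-5-en-1-yl)-3,5-dimethoxybenzene
Product: 6 2-(hex-5-en-1-yl)-4,6-dimethoxybenzaldehyde, via aryl iminium chloride 5 (not isolated)
Conditions: POCl3, DMF, 0 → 70 °C; then ice–water
Reagents that add atoms: N,N-dimethylformamide CN(C)C=O; water O
Why: Vilsmeier–Haack formylation of 5-alkylresorcinol dimethyl ethers goes ortho to the alkyl group and para to a methoxy group rather than between the two methoxy groups, the two such positions of 4 are equivalent, and the isolated alkene is not attacked by the chloroiminium ion.

Step 3
Reactants: 6 2-(hex-5-en-1-yl)-4,6-dimethoxybenzaldehyde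
Product: 7 2-(hex-5-en-1-yl)-6-hydroxy-4-methoxybenzaldehyde
Conditions: BCl3 (1.2 equiv), CH2Cl2, −78 → 0 °C; then H2O
Reagents that add atoms: none
Why: In this chelation-directed Lewis-acid ether cleavage, BCl3 bound to the aldehyde oxygen reaches only the neighbouring methoxy group through a six-membered chelate, so the ortho methyl ether falls and the para one stays, which tells the future ketal oxygen of ring C apart from the oxygen that remains OMe.

Step 4
Reactants: 7 2-(hex-5-en-1-yl)-6-hydroxy-4-methoxybenzaldehyde
Product: 8 3-bromo-2-(hex-5-en-1-yl)-6-hydroxy-4-methoxybenzaldehyde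
Conditions: NBS (1.0 equiv), MeCN, −20 → 0 °C, dark
Reagents that add atoms: N-bromosuccinimide O=C1CCC(=O)N1Br
Why: Electrophilic aromatic bromination with NBS in a polar solvent should go para to the free phenol, at the carbon flanked by OMe and the alkyl chain (the site halogenated in related 2,4-dioxygenated 6-alkylbenzoyl compounds), while the unactivated terminal alkene is much slower than the phenol ring under non-aqueous, non-radical conditions.

Step 5
Reactants: 8 3-bromo-2-(hex-5-en-1-yl)-6-hydroxy-4-methoxybenzaldehyde
Product: 9 3-bromo-2-(hex-5-en-1-yl)-4-methoxy-6-(methoxymethoxy)benzaldehyde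
Conditions: MOMCl, i-Pr2NEt, CH2Cl2, 0 °C → rt
Reagents that add atoms: chloromethyl methyl ether COCCl
Why: Williamson-type O-alkylation of the phenol with the α-chloro ether gives the MOM ether, which withstands the organolithium, phosphine, hydride and Grignard steps ahead and is removed by the acid of the last step.

Step 6
Reactants: 9 3-bromo-2-(hex-5-en-1-yl)-4-methoxy-6-(methoxymethoxy)benzaldehyde
Product: 12 3-formyl-2-(hex-5-en-1-yl)-6-methoxy-4-(methoxymethoxy)benzoic acid, via lithium α-morpholino alkoxide 10 (not isolated), via aryllithium 11 (not isolated)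
Conditions: lithium morpholide (morpholine + n-BuLi, 1.1 equiv), THF, −40 °C; t-BuLi (2.1 equiv), −78 °C; CO2 (g), −78 °C → rt; 1 M HCl to pH 3, 0 °C
Reagents that add atoms: carbon dioxide O=C=O
Why: Addition of the lithium amide masks the aldehyde in situ as a lithium α-amino alkoxide that is inert to t-BuLi, bromine–lithium exchange (far faster than any deprotonation at −78 °C) gives the aryllithium, carboxylation with CO2 installs the acid, and dilute acid on work-up collapses the hemiaminal back to the aldehyde.

Step 7
Reactants: 12 3-formyl-2-(hex-5-en-1-yl)-6-methoxy-4-(methoxymethoxy)benzoic acid; 13 (S)-pent-4-en-2-ol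
Product: 14 (R)-pent-4-en-2-yl 3-formyl-2-(hex-5-en-1-yl)-6-methoxy-4-(methoxymethoxy)benzoate
Conditions: PPh3, DIAD, toluene, 0 °C → rt
Reagents that add atoms: none
Why: Mitsunobu esterification forms the C–O bond at the alcohol carbon and not at the shielded carbonyl, so the di-ortho-substituted benzoic acid reacts readily, and SN2 displacement of the oxyphosphonium group inverts the (S)-alcohol to the (R)-configured ester carbon of the macrolide.

Step 8
Reactants: 14 (R)-pent-4-en-2-yl 3-formyl-2-(hex-5-en-1-yl)-6-methoxy-4-(methoxymethoxy)benzoate
Product: 16 macrolide aldehyde (saturated 12-membered (R)-lactone), via macrocyclic alkene 15 (not isolated)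
Conditions: second-generation Grubbs catalyst (H2IMes)(PCy3)Cl2Ru=CHPh (5 mol %), CH2Cl2 (2 mM), 40 °C; then solvent switch to EtOAc, Pd/C, Ph2S (cat.), H2 (1 atm), rt
Reagents that add atoms: none
Why: Ring-closing olefin metathesis of ester-tethered dienes of this kind is a well-precedented way to 12-membered resorcylic lactones, and the E/Z mixture is of no consequence because the sulfide-moderated Pd/C hydrogenation that follows saturates the alkene while leaving the aromatic aldehyde and the MOM ether alone.

Step 9
Reactants: 16 macrolide aldehyde
Product: 17 macrolide benzylic alcohol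
Conditions: NaBH4, MeOH–THF, 0 °C
Reagents that add atoms: none
Why: Borohydride reduction of the aryl aldehyde to the benzylic alcohol is chemoselective, since the hindered benzoate lactone and the MOM ether do not react with NaBH4 at 0 °C.

Step 10
Reactants: 17 macrolide benzylic alcohol
Product: 18 macrolide benzylic bromide (phenol as MOM ether)
Conditions: PPh3, CBr4, CH2Cl2, 0 °C; quick filtration through Et3N-deactivated silica; used at once
Reagents that add atoms: carbon tetrabromide BrC(Br)(Br)Br
Why: The Appel reaction converts the primary benzylic alcohol into the bromide under neutral conditions that spare the MOM ether, and because the ortho and para oxygen substituents make this bromide prone to ionisation it is kept cold and used the same day.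

Step 11
Reactants: 18 macrolide benzylic bromide; 19 furan-2(5H)-one
Product: 21 trans lactone macrolide (18 with Br replaced by the (3S,4S)-4-methyl-2-oxotetrahydrofuran-3-yl group), via magnesium enolate 20 (not isolated)
Conditions: 19 (3.0 equiv), CuBr·SMe2 (5 mol %), (R)-1-[(Sp)-2-(diphenylphosphino)ferrocenyl]ethyldicyclohexylphosphine (6 mol %), MeMgBr (2.8 equiv, slow addition), t-BuOMe, −78 °C; then 18 (1.0 equiv), THF–DMPU, −78 → −20 °C; aq NH4Cl
Reagents that add atoms: methylmagnesium bromide C[Mg]Br
Why: The monovalent copper–diphosphine complex, transmetallated by MeMgBr, forms a π-complex with the C3=C4 bond of 19, adds oxidatively to give a σ-bonded trivalent copper species at the β-carbon and reductively eliminates the C–CH3 bond, releasing magnesium enolate 20, which then displaces bromide from the activated benzylic carbon of 18 in an SN2 reaction. The closest known reaction type is the copper/ferrocenyl-diphosphine-catalysed conjugate addition of Grignard reagents to α,β-unsaturated lactones with trapping of the magnesium enolate by a reactive halide. No ring is closed. The methyl-bearing carbon is set by the chiral catalyst, and the α-carbon by the five-membered enolate itself, the electrophile entering anti to the new β-methyl group to give the trans (3S,4S) lactone. The step needs 1,4- over 1,2-addition (secured by the copper catalyst at −78 °C), no attack on the macrolide ester (a benzoate shielded by two ortho substituents) and no copper-catalysed methyl–benzyl coupling (MeMgBr is kept below the amount of 19 and is consumed before 18 is added). Because 18 is a single (R)-enantiomer, any minor enantiomer of 20 ends up as a diastereomer of 21 that chromatography should remove.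

Step 12
Reactants: 21 trans lactone macrolide
Product: 23 Lasiodiplactone A, via methyl lactol 22 (not isolated)
Conditions: MeLi (1.15 equiv), THF, −78 °C; then HCl in MeOH, −78 °C → rt; concentrate; TsOH·H2O (cat.), CH2Cl2, 4 Å MS, rt
Reagents that add atoms: methyllithium [Li]C
Why: Nucleophilic addition of methyllithium stops after one addition to the γ-lactone at −78 °C because the tetrahedral lithium alkoxide resists a second attack and the shielded macrolide benzoate is far slower, and acid then removes the MOM group (formaldehyde trapped as dimethoxymethane) and lets the phenol close onto the oxocarbenium ion of the lactol in a thermodynamically controlled ketalisation that can only give the cis fusion of rings C and D, so the ketal carbon follows the configuration of the neighbouring ring-fusion CH, whose favoured arrangement keeps the ring-D methyl group on the convex face.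

Compound list
1 | 3,5-dimethoxybenzyl bromide | COc1cc(CBr)cc(OC)c1 | starting material
2 | 5-bromopent-1-ene | C=CCCCBr | starting material
3 | pent-4-enylmagnesium bromide | C=CCCC[Mg]Br | intermediate
4 | 1-(hex-5-en-1-yl)-3,5-dimethoxybenzene | COc1cc(CCCCC=C)cc(OC)c1 | intermediate
5 | N-{[2-(hex-5-en-1-yl)-4,6-dimethoxyphenyl]methylidene}-N-methylmethanaminium chloride (aryl iminium chloride) | C[N+](C)=Cc1c(OC)cc(OC)cc1CCCCC=C.[Cl-] | intermediate
6 | 2-(hex-5-en-1-yl)-4,6-dimethoxybenzaldehyde | COc1cc(OC)c(C=O)c(CCCCC=C)c1 | intermediate
7 | 2-(hex-5-en-1-yl)-6-hydroxy-4-methoxybenzaldehyde | COc1cc(O)c(C=O)c(CCCCC=C)c1 | intermediate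
8 | 3-bromo-2-(hex-5-en-1-yl)-6-hydroxy-4-methoxybenzaldehyde | COc1cc(O)c(C=O)c(CCCCC=C)c1Br | intermediate
9 | 3-bromo-2-(hex-5-en-1-yl)-4-methoxy-6-(methoxymethoxy)benzaldehyde | COCOc1cc(OC)c(Br)c(CCCCC=C)c1C=O | intermediate
10 | lithium α-morpholino alkoxide of 9 (morpholide added to the aldehyde carbon) | [Li+].[O-]C(N1CCOCC1)c1c(OCOC)cc(OC)c(Br)c1CCCCC=C | intermediate
11 | aryllithium from 10 (Li in place of Br) | [Li+].[O-]C(N1CCOCC1)c1c(OCOC)cc(OC)c([Li])c1CCCCC=C | intermediate
12 | 3-formyl-2-(hex-5-en-1-yl)-6-methoxy-4-(methoxymethoxy)benzoic acid | COCOc1cc(OC)c(C(=O)O)c(CCCCC=C)c1C=O | intermediate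
13 | (S)-pent-4-en-2-ol | C[C@H](O)CC=C | starting material
14 | (R)-pent-4-en-2-yl 3-formyl-2-(hex-5-en-1-yl)-6-methoxy-4-(methoxymethoxy)benzoate | COCOc1cc(OC)c(C(=O)O[C@H](C)CC=C)c(CCCCC=C)c1C=O | intermediate
15 | macrocyclic alkene: ring-closed (R)-lactone ArC(=O)O–CH(CH3)–CH2–CH=CH–(CH2)4–Ar of 14, E/Z mixture | COc1cc(OCOC)c(C=O)c2c1C(=O)O[C@H](C)CC=CCCCC2 | intermediate
16 | macrolide aldehyde: saturated 12-membered (R)-lactone ArC(=O)O–CH(CH3)–(CH2)7–Ar bearing CHO, OMOM and OMe | COc1cc(OCOC)c(C=O)c2c1C(=O)O[C@H](C)CCCCCCC2 | intermediate
17 | macrolide benzylic alcohol (CH2OH in place of CHO of 16) | COc1cc(OCOC)c(CO)c2c1C(=O)O[C@H](C)CCCCCCC2 | intermediate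
18 | macrolide benzylic bromide (CH2Br, phenol as MOM ether) | COc1cc(OCOC)c(CBr)c2c1C(=O)O[C@H](C)CCCCCCC2 | intermediate
19 | furan-2(5H)-one | O=C1C=CCO1 | starting material
20 | bromomagnesium enolate of (S)-4-methyldihydrofuran-2(3H)-one | C[C@@H]1COC(O[Mg]Br)=C1 | intermediate
21 | trans lactone macrolide: (3S,4S)-4-methyl-2-oxotetrahydrofuran-3-yl attached through the benzylic CH2 | COc1cc(OCOC)c(C[C@H]3[C@H](C)COC3=O)c2c1C(=O)O[C@H](C)CCCCCCC2 | intermediate
22 | methyl lactol: 21 with the lactone C=O turned into C(OH)CH3, anomeric mixture in equilibrium with the open hydroxy ketone | COc1cc(OCOC)c(C[C@H]3[C@H](C)COC3(C)O)c2c1C(=O)O[C@H](C)CCCCCCC2 | intermediate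
23 | Lasiodiplactone A | COc1cc2c(c3c1C(=O)O[C@H](C)CCCCCCC3)C[C@H]1[C@H](C)CO[C@@]1(C)O2 | target

Total step count: 12. Longest linear sequence: 12 steps (1 and 2 to 23); 13 and 19 are bought and enter in steps 7 and 11.

Steps most likely to fail

1. Step 11. What may go wrong: weak facial discrimination in the methyl transfer to the small, flat butenolide, and slow SN2 attack of the magnesium enolate at a benzylic carbon with two ortho substituents, which gives the enolate time to add to unreacted butenolide. Fallback (sets out from 18, returns at 21): the two bonds are made in separate flasks. (S)-4-Methyldihydrofuran-2(3H)-one F1 is prepared on its own by Ru(OAc)2(BINAP)-catalysed asymmetric hydrogenation of commercial 4-methylfuran-2(5H)-one (CC1=CC(=O)OC1), with the BINAP antipode that gives the S lactone. LiN(SiMe3)2 in THF at −78 °C converts it into lithium enolate F2, which is more reactive than its magnesium counterpart and is benzylated by 18 (THF–DMPU, −78 → −40 °C) anti to the methyl group to give 21.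

2. Step 10. What may go wrong: ionisation of the benzylic bromide, assisted by the ortho-OMOM and para-OMe groups, followed by self-alkylation of the electron-rich ring or loss of the MOM group before the bromide can be used. Fallback (sets out from 16, returns at 23): no benzylic halide is made. Enolate 20, generated as in step 11, is trapped at −78 °C by aldehyde 16 in an aldol reaction to give hydroxy lactone F3 (carbinol epimers, trans on the lactone ring). Ionic hydrogenation (Et3SiH, CF3CO2H, CH2Cl2, 0 °C) removes the doubly activated benzylic hydroxyl group and the MOM group in one operation to give phenol lactone F4. MeLi (2.2 equiv, THF, −78 °C) then gives phenol lactol F5, which closes to 23 with TsOH in CH2Cl2.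

3. Step 6. What may go wrong: incomplete masking of the hindered aldehyde, so that t-BuLi adds to the carbonyl group, or protonation of the aryllithium before carboxylation. Fallback (sets out from 9, returns at 12): the aldehyde is masked in a separate, isolated step. HC(OMe)3, MeOH and PPTS give dimethyl acetal F6; t-BuLi (2.1 equiv, THF, −78 °C) followed by CO2 gives acetal acid F7; brief stirring with 1 M HCl in THF at 0 °C hydrolyses the acetal without loss of the MOM ether to return 12.

Further compounds
F1 | step 11 | (S)-4-methyldihydrofuran-2(3H)-one | C[C@@H]1COC(=O)C1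
F2 | step 11 | lithium enolate of (S)-4-methyldihydrofuran-2(3H)-one | C[C@@H]1COC(O[Li])=C1
F3 | step 10 | hydroxy lactone: aldol adduct of 20 and 16, ArCH(OH) on the lactone α-carbon, trans to the methyl group | COc1cc(OCOC)c(C(O)[C@H]3[C@H](C)COC3=O)c2c1C(=O)O[C@H](C)CCCCCCC2
F4 | step 10 | phenol lactone (21 without the MOM group) | COc1cc(O)c(C[C@H]3[C@H](C)COC3=O)c2c1C(=O)O[C@H](C)CCCCCCC2
F5 | step 10 | phenol lactol (22 without the MOM group) | COc1cc(O)c(C[C@H]3[C@H](C)COC3(C)O)c2c1C(=O)O[C@H](C)CCCCCCC2
F6 | step 6 | 3-bromo-2-(hex-5-en-1-yl)-4-methoxy-6-(methoxymethoxy)benzaldehyde dimethyl acetal | COCOc1cc(OC)c(Br)c(CCCCC=C)c1C(OC)OC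
F7 | step 6 | 3-(dimethoxymethyl)-2-(hex-5-en-1-yl)-6-methoxy-4-(methoxymethoxy)benzoic acid | COCOc1cc(OC)c(C(=O)O)c(CCCCC=C)c1C(OC)OC
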